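**Remark (assumption and numbering):** cembrane numbering is used throughout: ring C1–C14; C1 carries C15, which bears the lactone carbonyl C16 and the methyl C17; C18 on C4, C19 on C8, C20 on C12. The target is read as (1R,3R,4S,7R,11S,12S,15S). The C15 methyl is introduced after the key step.

## Retrosynthetic overview

1. The hydroperoxide comes last by a Schenck ene reaction on the 7,8-alkene of lactone 19. The C15 methyl comes from enolate methylation of 17, and C1–H from CuH conjugate reduction of the unsaturated lactone 16.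
2. Key disconnection: C1–C2 and O–C3 of 16 are made together from acyclic 13. A sulfonyl carbanion at C1 closes the 14-membered ring on C2–I, the C16 carboxylate then opens the adjacent 3,4-epoxide at C3 to the δ-lactone, and sulfinate leaves.
3. Enabling feature: in the δ-lactone ring (O, C16, C15, C1, C2, C3), the methylene C2 lies between C1 (β to the carbonyl) and C3, and C3–O(lactone)/C4–OH is the anti-opened form of an (E)-trisubstituted epoxide. CH2(2)–I plus the oxirane carbon C3 is therefore a 1,2-bis-electrophile, matched by the C1/O bis-nucleophile of a β-sulfonyl propanoate.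
4. 13 comes from bis(epoxy iodide) 10 and 3-(phenylsulfonyl)propanoic acid 11. 10 comes from farnesyl acetate by SeO2 oxidation, one-carbon extension (Wittig, 9-BBN), Sharpless epoxidation (allylic end) and hydroxamate–Hf epoxidation (homoallylic end).
5. Ring order: the two oxiranes, then the 14-membered carbocycle and the δ-lactone in one operation; the 7,8-alkene is functionalised last.

Key step: step 9

## Route

Step 1
Reactants: 1 (2E,6E)-farnesyl acetate
Product: 2 (2E,6E,10E)-12-hydroxy-3,7,11-trimethyldodeca-2,6,10-trien-1-yl acetate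
Conditions: SeO2 (cat.), t-BuOOH, salicylic acid (cat.), CH2Cl2, 0 °C → rt
Reagents that add atoms: tert-butyl hydroperoxide CC(C)(C)OO (net oxygen source; SeO2 is the catalytic carrier)
Why: Riley-type SeO2 allylic oxidation (ene/[2,3] sequence) is selective for the (E)-methyl of the terminal trisubstituted alkene and gives the (10E)-allylic alcohol.

Step 2
Reactants: 2 (2E,6E,10E)-12-hydroxyfarnesyl acetate
Product: 3 (2E,6E,10E)-3,7,11-trimethyl-12-oxododeca-2,6,10-trien-1-yl acetate
Conditions: MnO2, CH2Cl2, rt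
Reagents that add atoms: none
Why: MnO2 oxidises only the free allylic alcohol to the enal; no stereocentre is involved and the acetate-protected allylic position is inert.

Step 3
Reactants: 3 (2E,6E,10E)-12-oxofarnesyl acetate
Product: 4 (2E,6E,10E)-3,7,11-trimethyltrideca-2,6,10,12-tetraen-1-yl acetate
Conditions: Ph3PCH3Br, KHMDS, THF, −78 → 0 °C
Reagents that add atoms: methyltriphenylphosphonium bromide C[P+](c1ccccc1)(c1ccccc1)c1ccccc1.[Br-]
Why: Wittig methylenation of the enal adds the future C14 as a terminal vinyl group; the non-stabilised ylide reacts with the aldehyde far faster than with the acetate and the alkene geometries are untouched.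

Step 4
Reactants: 4 (2E,6E,10E)-3,7,11-trimethyltrideca-2,6,10,12-tetraen-1-yl acetate
Product: 7 (2E,6E,10E)-3,7,11-trimethyltrideca-2,6,10-triene-1,13-diol, via B-alkyl-9-BBN adduct 5 (not isolated), via 13-hydroxy acetate 6 (not isolated)
Conditions: 9-BBN, THF, 0 °C → rt; then NaOH, H2O2, 0 → 40 °C
Reagents that add atoms: hydrogen peroxide OO
Why: anti-Markovnikov hydroboration with 9-BBN takes only the monosubstituted terminus of the diene, and the alkaline peroxide work-up oxidises the C–B bond and saponifies the acetate, freeing both hydroxyl groups needed as directing groups.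

Step 5
Reactants: 7 (2E,6E,10E)-3,7,11-trimethyltrideca-2,6,10-triene-1,13-diol
Product: 8 (2S,3S,6E,10E)-2,3-epoxy-3,7,11-trimethyltrideca-6,10-diene-1,13-diol
Conditions: Ti(OiPr)4, L-(+)-DET, t-BuOOH, 4 Å MS, CH2Cl2, −20 °C
Reagents that add atoms: tert-butyl hydroperoxide CC(C)(C)OO
Why: Sharpless asymmetric epoxidation; L-(+)-tartrate delivers oxygen to the face that gives the (2S,3S)-epoxy alcohol (as for geraniol), and the homoallylic alcohol and the isolated alkenes should not react under these conditions.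

Step 6
Reactants: 8 (2S,3S,6E,10E)-2,3-epoxy-3,7,11-trimethyltrideca-6,10-diene-1,13-diol
Product: 9 (2S,3S,6E,10S,11S)-2,3:10,11-diepoxy-3,7,11-trimethyltridec-6-ene-1,13-diol
Conditions: Hf(OtBu)4 (cat.), chiral bis-hydroxamic acid ligand (enantiomer giving the 10S,11S epoxide), cumene hydroperoxide, DMPU, 4 Å MS, toluene, 0 °C
Reagents that add atoms: cumene hydroperoxide CC(C)(OO)c1ccccc1
Why: hydroxyl-directed asymmetric epoxidation of a homoallylic alcohol (hafnium/bis-hydroxamic acid catalysis); the ligand sets the (10S,11S) oxirane on the (E)-alkene, and the 6,7-alkene is too remote from either hydroxyl group to be delivered to.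

Step 7
Reactants: 9 (2S,3S,6E,10S,11S)-2,3:10,11-diepoxy-3,7,11-trimethyltridec-6-ene-1,13-diol
Product: 10 (2R,3S,6E,10S,11S)-2,3:10,11-diepoxy-1,13-diiodo-3,7,11-trimethyltridec-6-ene
Conditions: I2, PPh3, imidazole, CH2Cl2, 0 °C
Reagents that add atoms: iodine II
Why: Appel-type (Garegg–Samuelsson) iodination of both primary alcohols under imidazole buffering, which spares the epoxides; no stereocentre is touched (the descriptor at C2 changes to R only through the new priority of CH2I).

Step 8
Reactants: 10 (2R,3S,6E,10S,11S)-2,3:10,11-diepoxy-1,13-diiodo-3,7,11-trimethyltridec-6-ene; 11 3-(phenylsulfonyl)propanoic acid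
Product: 13 (6S,7S,10E,14S,15R)-6,7:14,15-diepoxy-16-iodo-6,10,14-trimethyl-3-(phenylsulfonyl)hexadec-10-enoic acid (both C3 epimers), via dilithiated sulfonyl propanoate 12 (not isolated)
Conditions: 11, LDA (2.05 equiv), THF–DMPU, −78 → 0 °C; add to 10 (1.5 equiv), THF, −78 → −30 °C; cold dil. HCl to pH 4
Reagents that add atoms: none
Why: C-alkylation of the dilithiated β-sulfonyl carboxylic acid (a β-acylvinyl anion equivalent) by SN2 at the unhindered homo-iodide, which should react much faster than the iodide flanked by the oxirane; the new sulfonyl-bearing centre is erased in step 9.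

Step 9
Reactants: 13 (6S,7S,10E,14S,15R)-6,7:14,15-diepoxy-16-iodo-6,10,14-trimethyl-3-(phenylsulfonyl)hexadec-10-enoic acid
Product: 16 (3R,4S,7E,11S,12S)-11,12-epoxy-4-hydroxy-17-norcembra-1(15),7-dien-16,3-olide, via macrocyclic sulfonyl carboxylate 14 (not isolated), via sulfonyl hydroxy lactone 15 (not isolated)
Conditions: LDA (2.1 equiv), THF–DMPU (10:1), 2 mM, −78 → 0 °C; then DBU (0.5 equiv), 55 °C
Reagents that add atoms: none
Why: LDA turns 13 into its carboxylate and tertiary α-sulfonyl carbanion, which closes the 14-membered carbocycle by SN2 at C2–I (14-exo-tet); on warming, the C16 carboxylate, now held five atoms from C3, opens the Sharpless oxirane at C3 (6-exo-tet, anti) to the δ-lactone, and the β-sulfonyl lactone loses lithium benzenesulfinate by E1cB, so the sulfone that activated C1 is removed in the same flask. The closest known reaction types are the alkylation of dilithiated 3-(arylsulfonyl)propanoic acids followed by lactone closure and sulfinate loss to unsaturated lactones, and sulfone-carbanion macro-alkylation to 14-membered cembranoid rings; here the two electrophilic carbons are adjacent atoms of one chain. C3 is set by clean inversion at the oxirane carbon ((3S,4S)-epoxide in 14 becomes the (3R)-lactone C–O in 15), C4 keeps its C–O bond and becomes the tertiary alcohol, C1 becomes sp2 so both epimers of 13 converge, and the 11,12-epoxide and 7,8-alkene are spectators. The selectivities needed are C- over O-alkylation (carbanion far more nucleophilic than lithium carboxylate), ring closure over attack on the nearer 11,12-epoxide (4-exo at a fully substituted carbon or 5-endo, both expected to be slow), and 6-exo over 7-endo lactonisation (basic conditions favour SN2 at the secondary C3).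

Step 10
Reactants: 16 (3R,4S,7E,11S,12S)-11,12-epoxy-4-hydroxy-17-norcembra-1(15),7-dien-16,3-olide
Product: 17 (1R,3R,4S,7E,11S,12S)-11,12-epoxy-4-hydroxy-17-norcembr-7-en-16,3-olide
Conditions: Cu(OAc)2·H2O (5 mol %), p-tol-BINAP (matched enantiomer), (EtO)2MeSiH, t-BuOH, toluene, 0 °C; aq. NH4F
Reagents that add atoms: none
Why: copper hydride conjugate reduction of a β,β-disubstituted unsaturated lactone (Stryker/Buchwald type); hydride should add to C1 anti to the bulky C3 substituent, reinforced by the matched ligand, placing C14 cis to C4 (1R), while the epoxide, isolated alkene and lactone carbonyl are not reduced.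

Step 11
Reactants: 17 (1R,3R,4S,7E,11S,12S)-11,12-epoxy-4-hydroxy-17-norcembr-7-en-16,3-olide
Product: 19 (1R,3R,4S,7E,11S,12S,15S)-11,12-epoxy-4-hydroxycembr-7-en-16,3-olide, via dilithium alkoxide enolate 18 (not isolated)
Conditions: LDA (2.2 equiv), THF, −78 °C; MeI, −78 → −40 °C; AcOH quench (DBU, toluene, rt if C15 needs equilibration)
Reagents that add atoms: iodomethane CI
Why: lactone enolate alkylation anti to the C1 substituent gives the trans (15S) methyl, which is also the thermodynamic all-equatorial isomer; the second equivalent of base covers the tertiary alkoxide, which should not be methylated at low temperature.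

Step 12
Reactants: 19 (1R,3R,4S,7E,11S,12S,15S)-11,12-epoxy-4-hydroxycembr-7-en-16,3-olide
Product: 20 (1R,3R,4S,7R,11S,12S,15S)-11,12-epoxy-7-hydroperoxy-4-hydroxycembr-8(19)-en-16,3-olide (target)
Conditions: O2, tetraphenylporphyrin (cat.), hν, CH2Cl2, −20 °C
Reagents that add atoms: oxygen O=O
Why: Schenck ene reaction of singlet oxygen on the only alkene; the cis effect directs abstraction to the C19 methyl on the more substituted side, giving the C7 hydroperoxide with the exocyclic methylene, and attack on the exposed face of the macrocycle is expected to give (7R).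

## Compound list

1 | (2E,6E)-farnesyl acetate | CC(=O)OC/C=C(\C)CC/C=C(\C)CCC=C(C)C | starting material
2 | (2E,6E,10E)-12-hydroxy-3,7,11-trimethyldodeca-2,6,10-trien-1-yl acetate | CC(=O)OC/C=C(\C)CC/C=C(\C)CC/C=C(\C)CO | intermediate
3 | (2E,6E,10E)-3,7,11-trimethyl-12-oxododeca-2,6,10-trien-1-yl acetate | CC(=O)OC/C=C(\C)CC/C=C(\C)CC/C=C(\C)C=O | intermediate
4 | (2E,6E,10E)-3,7,11-trimethyltrideca-2,6,10,12-tetraen-1-yl acetate | CC(=O)OC/C=C(\C)CC/C=C(\C)CC/C=C(\C)C=C | intermediate
5 | 9-[(3E,7E,11E)-13-acetoxy-3,7,11-trimethyltrideca-3,7,11-trien-1-yl]-9-borabicyclo[3.3.1]nonane | CC(=O)OC/C=C(\C)CC/C=C(\C)CC/C=C(\C)CCB1C2CCCC1CCC2 | intermediate (not isolated)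
6 | (2E,6E,10E)-13-hydroxy-3,7,11-trimethyltrideca-2,6,10-trien-1-yl acetate | CC(=O)OC/C=C(\C)CC/C=C(\C)CC/C=C(\C)CCO | intermediate (not isolated)
7 | (2E,6E,10E)-3,7,11-trimethyltrideca-2,6,10-triene-1,13-diol | OC/C=C(\C)CC/C=C(\C)CC/C=C(\C)CCO | intermediate
8 | (2S,3S,6E,10E)-2,3-epoxy-3,7,11-trimethyltrideca-6,10-diene-1,13-diol | OC[C@@H]1O[C@@]1(C)CC/C=C(\C)CC/C=C(\C)CCO | intermediate
9 | (2S,3S,6E,10S,11S)-2,3:10,11-diepoxy-3,7,11-trimethyltridec-6-ene-1,13-diol | OC[C@@H]1O[C@@]1(C)CC/C=C(\C)CC[C@@H]1O[C@@]1(C)CCO | intermediate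
10 | (2R,3S,6E,10S,11S)-2,3:10,11-diepoxy-1,13-diiodo-3,7,11-trimethyltridec-6-ene | IC[C@@H]1O[C@@]1(C)CC/C=C(\C)CC[C@@H]1O[C@@]1(C)CCI | intermediate
11 | 3-(phenylsulfonyl)propanoic acid | OC(=O)CCS(=O)(=O)c1ccccc1 | starting material
12 | lithium 3-lithio-3-(phenylsulfonyl)propanoate | [Li+].[Li+].[O-]C(=O)C[CH-]S(=O)(=O)c1ccccc1 | intermediate (not isolated)
13 | (6S,7S,10E,14S,15R)-6,7:14,15-diepoxy-16-iodo-6,10,14-trimethyl-3-(phenylsulfonyl)hexadec-10-enoic acid (C3 epimers) | IC[C@@H]1O[C@@]1(C)CC/C=C(\C)CC[C@@H]1O[C@@]1(C)CCC(CC(=O)O)S(=O)(=O)c1ccccc1 | intermediate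
14 | lithium 2-[(3S,4S,7E,11S,12S)-3,4:11,12-diepoxy-4,8,12-trimethyl-1-(phenylsulfonyl)cyclotetradec-7-en-1-yl]acetate (C1 epimers) | [Li+].[O-]C(=O)CC1(S(=O)(=O)c2ccccc2)C[C@@H]2O[C@@]2(C)CC/C=C(\C)CC[C@@H]2O[C@@]2(C)CC1 | intermediate (not isolated)
15 | lithium alkoxide of (3R,4S,7E,11S,12S)-11,12-epoxy-4-hydroxy-1-(phenylsulfonyl)-17-norcembr-7-en-16,3-olide (C1 epimers) | O=C1CC2(S(=O)(=O)c3ccccc3)C[C@@H](O1)[C@@](C)([O-])CC/C=C(\C)CC[C@@H]3O[C@@]3(C)CC2.[Li+] | intermediate (not isolated)
16 | (3R,4S,7E,11S,12S)-11,12-epoxy-4-hydroxy-17-norcembra-1(15),7-dien-16,3-olide | O=C1C=C2C[C@@H](O1)[C@@](C)(O)CC/C=C(\C)CC[C@@H]3O[C@@]3(C)CC2 | intermediate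
17 | (1R,3R,4S,7E,11S,12S)-11,12-epoxy-4-hydroxy-17-norcembr-7-en-16,3-olide | O=C1C[C@H]2C[C@@H](O1)[C@@](C)(O)CC/C=C(\C)CC[C@@H]3O[C@@]3(C)CC2 | intermediate
18 | dilithium alkoxide enolate of 17 | [Li+].[Li+].[O-]C1=C[C@H]2C[C@@H](O1)[C@@](C)([O-])CC/C=C(\C)CC[C@@H]3O[C@@]3(C)CC2 | intermediate (not isolated)
19 | (1R,3R,4S,7E,11S,12S,15S)-11,12-epoxy-4-hydroxycembr-7-en-16,3-olide | O=C1[C@@H](C)[C@H]2C[C@@H](O1)[C@@](C)(O)CC/C=C(\C)CC[C@@H]3O[C@@]3(C)CC2 | intermediate
20 | (1R,3R,4S,7R,11S,12S,15S)-11,12-epoxy-7-hydroperoxy-4-hydroxycembr-8(19)-en-16,3-olide | C=C1CC[C@@H]2O[C@@]2(C)CC[C@@H]2C[C@@H](OC(=O)[C@H]2C)[C@@](C)(O)CC[C@H]1OO | target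

## Summary

Total step count: 12. Longest linear sequence: 12 steps (1 → 20); 11 enters at step 8.

Steps most likely to fail:

**1. Step 9 (key step).** The tertiary carbanion may attack the nearer 11,12-epoxide (four- or five-membered ring formation) or another molecule (oligomerisation) faster than it closes the 14-membered ring, and lactonisation could stray to the tertiary oxirane carbon.

**2. Step 12.** Hydrogen abstraction may go to C6–H instead of the C19 methyl (giving the tertiary 8-hydroperoxide), and facial selectivity at C7 may be poor.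
Fallback, setting out from 19 and returning at 20: the (7S)-hydroperoxide F1, the C7 epimer formed beside 20, would be reduced with PPh3 to the (7S)-allylic alcohol F2. MsCl/Et3N at −30 °C would give the allylic mesylate F3. Displacement with 2-methoxyprop-2-yl hydroperoxide and CsOH (DMF, 0 °C) would invert C7 to the (7R)-perketal F4. Aqueous acetic acid would then release 20. Stereocontrol then rests on an SN2 inversion instead of the face selectivity of singlet oxygen.

**3. Step 8.** Site selectivity between the two primary iodides may be lost; a linchpin attached at the epoxide-flanked end would, once deprotonated in step 9, close a cyclopropane onto the 3,4-epoxide.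
Fallback, setting out from 9 and returning at 16: TsCl/Et3N/DMAP would give the bis-tosylate F5. NaI (1.1 equiv, acetone, rt) should exchange only the unhindered tosylate, giving the iodo tosylate F6, which is neutral and can be purified from any regioisomer. Dianion 12 then meets one iodide and one much less reactive epoxy tosylate and would give the sulfonyl acid tosylate F7. LDA with LiI at high dilution, then DBU, would close F7 through 14 and 15 to 16. The differentiation then rests on two different leaving groups and a separable intermediate.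

## Further compounds

F1 | step 12 | (1R,3R,4S,7S,11S,12S,15S)-11,12-epoxy-7-hydroperoxy-4-hydroxycembr-8(19)-en-16,3-olide (C7 epimer of 20) | O=C1[C@@H](C)[C@H]2C[C@@H](O1)[C@@](C)(O)CC[C@H](OO)C(=C)CC[C@@H]3O[C@@]3(C)CC2
F2 | step 12 | (1R,3R,4S,7S,11S,12S,15S)-11,12-epoxy-4,7-dihydroxycembr-8(19)-en-16,3-olide | O=C1[C@@H](C)[C@H]2C[C@@H](O1)[C@@](C)(O)CC[C@H](O)C(=C)CC[C@@H]3O[C@@]3(C)CC2
F3 | step 12 | 7-O-methanesulfonate of F2 | O=C1[C@@H](C)[C@H]2C[C@@H](O1)[C@@](C)(O)CC[C@H](OS(C)(=O)=O)C(=C)CC[C@@H]3O[C@@]3(C)CC2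
F4 | step 12 | (7R)-7-[(2-methoxypropan-2-yl)peroxy] derivative (perketal of 20) | O=C1[C@@H](C)[C@H]2C[C@@H](O1)[C@@](C)(O)CC[C@@H](OOC(C)(C)OC)C(=C)CC[C@@H]3O[C@@]3(C)CC2
F5 | step 8 | (2S,3S,6E,10S,11S)-2,3:10,11-diepoxy-3,7,11-trimethyltridec-6-ene-1,13-diyl bis(4-methylbenzenesulfonate) | Cc1ccc(cc1)S(=O)(=O)OC[C@@H]1O[C@@]1(C)CC/C=C(\C)CC[C@@H]1O[C@@]1(C)CCOS(=O)(=O)c1ccc(C)cc1
F6 | step 8 | (2S,3S,6E,10S,11S)-2,3:10,11-diepoxy-13-iodo-3,7,11-trimethyltridec-6-en-1-yl 4-methylbenzenesulfonate | Cc1ccc(cc1)S(=O)(=O)OC[C@@H]1O[C@@]1(C)CC/C=C(\C)CC[C@@H]1O[C@@]1(C)CCI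
F7 | step 8 | (6S,7S,10E,14S,15S)-6,7:14,15-diepoxy-6,10,14-trimethyl-3-(phenylsulfonyl)-16-(tosyloxy)hexadec-10-enoic acid (C3 epimers) | Cc1ccc(cc1)S(=O)(=O)OC[C@@H]1O[C@@]1(C)CC/C=C(\C)CC[C@@H]1O[C@@]1(C)CCC(CC(=O)O)S(=O)(=O)c1ccccc1
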